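I decide to judge each flask by the odds of Q against X, the plain ratio of the two, and I put the zero of the scale at even odds, one to one, where Q holds a share of 0.5 of Q plus X.

| setting | grey | green | amber | Sunday's | Saturday's | Friday's | Tuesday's | Thursday's |
|---|---|---|---|---|---|---|---|---|
| G | 0.10 M | 0.067 M | 0.15 M | 0.10 M (fed, over 5.0 min) | 0.10 M | 0.10 M | 0.10 M (fed, over 5.0 min) | 0.10 M |
| Z | 0.40 M | 0.40 M | 0.40 M | 0.400 M | 0.400 M (fed, over 30 s) | 0.400 M (fed, over 5.0 min) | 0.400 M | 0.400 M (in portions, 5, over 5.0 min) |
| L | 0.050 M | 0.050 M | 0.050 M | 0.0500 M | 0.0500 M | 0.0500 M | 0.0500 M | 0.0500 M |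
| temperature | 20 °C | 31 °C | 20 °C | 25 °C | 25 °C | 25 °C |  | 25 °C |
| remark | run made earlier | run made earlier | run made earlier | all else is in the flask from the start; the feed brings no volume worth counting | all else is in the flask from the start; the feed brings no volume worth counting | all else is in the flask from the start; the feed brings no volume worth counting | the addition at −5 °C, then warmed to 25 °C; the feed brings no volume worth counting | first portion at the start, last at 5.0 min |
| time |  |  |  | 6.0 min | 6.0 min | 6.0 min | 6.0 min | 6.0 min |

- grey (time / min: Q / %, X / %): 0.250: 10.3, 6.8; 0.667: 19.7, 13.9; 1.33: 24.9, 20.1; 2.00: 25.4, 23.1; 3.00: 23.9, 26.8; 4.00: 21.6, 29.8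
- green (time / min: Q / %, X / %): 0.500: 24.6, 16.4; 1.33: 18.3, 25.3; 2.50: 10.4, 31.8; 4.00: 5.5, 35.3; 6.00: 2.5, 37.0; 8.00: 1.6, 37.7
- amber (time / min: Q / %, X / %): 0.500: 16.8, 11.0; 1.00: 22.4, 16.7; 1.50: 25.3, 19.6; 2.50: 26.1, 24.4; 4.00: 23.1, 28.7; 8.00: 15.0, 36.0

(scatter of a reading: 0.3 percentage points)



- the best flask by share of Q in Q plus X; "all alike" if 1.5 percentage points covers them all (Sunday's / Saturday's / Friday's / Tuesday's / Thursday's / all alike)
- share of Q in Q plus X at the end, Sunday's
- share of Q in Q plus X at the end, Saturday's
- share of Q in Q plus X at the end, Friday's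
- share of Q in Q plus X at the end, Tuesday's
- share of Q in Q plus X at the end, Thursday's

The first readings show odds of 1.51 in grey, 1.50 in green and 1.53 in amber, so fresh product starts on Q's side of even. The odds then sink towards X, which I read as kinetic giving way to thermodynamic control. Read from the first reading to a later one, their logarithm falls at 0.197 min⁻¹ in grey at 20 °C and at 0.647 min⁻¹ in green at 31 °C. Drawing a straight line through the logarithms of these two rates against temperature gives 0.338 min⁻¹ at 25 °C, and from it 2.05 min. This is what I carry: the odds halving time, the time in which the ratio of Q to X falls by a factor of two. By hand, then, a setting counts through the average time that product sits before the reading, taking product to form as the feed enters.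

Take the quick feed first. Saturday's flask gets its Z in 30 s, so I take product to sit 5.75 min on average, and I reckon a share of 17.8%.

Next, stretch the feed over 5.0 min, as Friday's and Sunday's do, or split it into portions, as Thursday's does. I then take product to sit 3.50 min on average, and I reckon 31.7% for each of these flasks.

Last, chill the feed. Tuesday's flask takes its G at −5 °C, where the same line, carried beyond the runs, puts the halving time at 52.9 min, much longer than the feed. I therefore count just the warm 1.00 min, which gives 51.9%.

The forecast names Tuesday's as best, with 52% there, 32% for Friday's and 32% for Thursday's, and it says “Metering Z delays formation”. For Sunday's it gives 21% against my 31.7%, and for Saturday's 20.5% against my 17.8%.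

The flasks give 48.0% for Tuesday's, 45.8% for Thursday's, 45.2% for Friday's, 38.8% for Sunday's and 23.6% for Saturday's, so Tuesday's is best.

    G + L → E (k = 13.0 L mol⁻¹ min⁻¹, Ea = 53.0 kJ mol⁻¹)
    G + Z ⇌ Q (K = 2.80 L mol⁻¹, k = 2.10 L mol⁻¹ min⁻¹, Ea = 69.0 kJ mol⁻¹, ΔH = −30.0 kJ mol⁻¹)
    Z → D (k = 0.0620 min⁻¹, Ea = 92.0 kJ mol⁻¹)
    G + 2 Z → X (k = 2.90 L² mol⁻² min⁻¹, Ea = 46.0 kJ mol⁻¹)
    (constants at 25 °C)

At the end of Saturday's flask, the relaxation half-life of G + Z and Q by that step alone, both ways together, is 0.557 min, shorter than the time 6.0 min. At that moment in Saturday's flask, Q stands at 10.4% of the G charged against 33.6% for X. Started from the share of 34.5% in Saturday's flask at 4.0 min, the halving time 2.05 min gives 21.1% at 6.0 min, and the flask stands at 23.6%. Started from Sunday's end of feed, with Q at 16.7% and X at 21.5%, it gives 35.6%, and Sunday's flask stands at 38.8%.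

(The readings are calculated with constants of no real substance, noise included.)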